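**Plan**

1. Retrosynthesis: the C5–OH and C6–OH bonds are cut first (trans-diol ⇐ 5,6-epoxide ⇐ C5=C6 alkene). The C7–O bond is then traced back to a C5–S bond by a [2,3] shift. Last, C4a–C5 and C8a–C8 are cut together, giving a 4-pyranone dienophile and a (1E,3E)-1-aryloxy-4-(phenylsulfanyl)butadiene that already carries the second chromone through the C8–O–aryl bond.
2. Enabling feature: the carbocycle (C4a, C5, C6, C7, C8, C8a) is joined to the pyranone only through C4a=C8a, which is the C2=C3 bond of a monocyclic 4-pyranone, and C5 and C8 are the hetero-substituted ends of a four-carbon unit. A methanesulfinyl group on the future C8a activates this bond, differentiates its faces and then leaves as a sulfenic acid.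
3. Forward order: the two heteroaromatic rings are made first (pyranone by acylation/cyclisation, chromone by Claisen condensation/cyclodehydration), then the diene chain is built on the phenol, then the carbocycle is closed by [4+2] cycloaddition, then oxygen is transposed and the alkene anti-dihydroxylated.
4. Stereochemistry: the sulfur stereocentre (catalytic asymmetric sulfoxidation) sets C5 and C8 in the cycloaddition; the (E,E)-diene makes them cis; the suprafacial [2,3] shift copies C5 onto C7; epoxidation anti to the C7/C8 substituents and inversion at C5 set C6 and C5.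

Key step: step 9

Abbreviation used in names: Ar = 7-methoxy-4-oxo-2-(2-phenylethyl)-4H-chromen-6-yl.
Assumption: propynal is taken as a purchasable reagent that is distilled before use.

**Step 1**
Reactants: 1 4,4-bis(methylsulfanyl)but-3-en-2-one; 2 3-phenylpropanoyl chloride
Product: 4 2-(methylsulfanyl)-6-(2-phenylethyl)-4H-pyran-4-one, via enolized diketone 3 (not isolated)
Conditions: LiN(SiMe3)2 (2 equiv), 1 (2 equiv), THF, −78 °C; then 2 (1 equiv); then CF3CO2H, CH2Cl2, 23 °C
Reagents that add atoms: none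
Why: Claisen-type C-acylation of the lithium enolate of the methyl ketone should give diketone 3, whose enol oxygen adds to the ketene dithioacetal carbon in a 6-endo addition–elimination with loss of methanethiol (the pyranone counterpart of the 2-(methylsulfanyl)chromone synthesis); no stereocentre is formed.

**Step 2**
Reactants: 4 2-(methylsulfanyl)-6-(2-phenylethyl)-4H-pyran-4-one
Product: 5 2-(methanesulfinyl)-6-(2-phenylethyl)-4H-pyran-4-one
Conditions: Ti(OiPr)4 (0.2 equiv), diethyl tartrate (0.4 equiv, the enantiomer that delivers the sulfur configuration needed in step 9), iPrOH, 4 Å molecular sieves, cumene hydroperoxide (1.1 equiv), CH2Cl2, −20 °C; recrystallisation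
Reagents that add atoms: cumene hydroperoxide, CC(C)(OO)c1ccccc1
Why: Kagan–Modena asymmetric sulfoxidation, in which the tartrate-modified titanium peroxide should distinguish the two sulfur lone pairs of this hetaryl methyl sulfide as it does for aryl methyl sulfides, so that the tartrate is expected to give mainly one enantiomer of the sulfoxide and recrystallisation should raise the enantiomeric purity.

**Step 3**
Reactants: 6 1-(2-hydroxy-4-methoxyphenyl)ethan-1-one (paeonol)
Product: 8 1-(2,5-dihydroxy-4-methoxyphenyl)ethan-1-one, via aryl sulfate 7 (not isolated)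
Conditions: K2S2O8, aq. NaOH, 15 °C; then HCl, 90 °C
Reagents that add atoms: potassium peroxodisulfate, [K+].[K+].[O-]S(=O)(=O)OOS(=O)(=O)[O-]
Why: Elbs persulfate oxidation, in which the phenolate is attacked by peroxodisulfate para to the hydroxyl group (C5) and acid hydrolysis of aryl sulfate 7 should free the hydroquinone; no stereocentre is formed.

**Step 4**
Reactants: 8 1-(2,5-dihydroxy-4-methoxyphenyl)ethan-1-one
Product: 9 1-[5-(benzyloxy)-2-hydroxy-4-methoxyphenyl]ethan-1-one
Conditions: BnBr (1.05 equiv), K2CO3, acetone, 23 °C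
Reagents that add atoms: benzyl bromide, BrCc1ccccc1
Why: Williamson etherification, selective for the 5-OH because the 2-OH is hydrogen-bonded to the acetyl carbonyl and far less nucleophilic.

**Step 5**
Reactants: 9 1-[5-(benzyloxy)-2-hydroxy-4-methoxyphenyl]ethan-1-one; 10 ethyl 3-phenylpropanoate
Product: 12 6-(benzyloxy)-7-methoxy-2-(2-phenylethyl)-4H-chromen-4-one, via β-diketone 11 (not isolated)
Conditions: NaH (4 equiv), THF, 65 °C; aq. HCl; then p-TsOH·H2O, toluene, 80 °C
Reagents that add atoms: none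
Why: Crossed Claisen condensation of the acetophenone enolate with the ester should give β-diketone 11, which cyclodehydrates under acid to the chromone (the usual entry to 2-(2-phenylethyl)chromones).

**Step 6**
Reactants: 12 6-(benzyloxy)-7-methoxy-2-(2-phenylethyl)-4H-chromen-4-one
Product: 13 6-hydroxy-7-methoxy-2-(2-phenylethyl)-4H-chromen-4-one
Conditions: H2 (1 atm), Pd/C (10 wt % Pd on carbon), EtOAc–MeOH, 23 °C
Reagents that add atoms: none
Why: Hydrogenolysis of the benzyl ether, which at 1 atm and short reaction time should be faster than reduction of the chromone C2=C3 bond.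

**Step 7**
Reactants: 13 6-hydroxy-7-methoxy-2-(2-phenylethyl)-4H-chromen-4-one; 14 propynal
Product: 15 (2E)-3-(ArO)prop-2-enal
Conditions: DABCO (10 mol %), CH2Cl2, 0 °C
Reagents that add atoms: none
Why: Amine-catalysed oxa-Michael addition of the phenol to the ynal, in which reversible addition–elimination through the β-ammonium enal should deliver the thermodynamically favoured (E)-β-aryloxy enal.

**Step 8**
Reactants: 15 (2E)-3-(ArO)prop-2-enal; 16 diethyl [(phenylsulfanyl)methyl]phosphonate
Product: 17 7-methoxy-2-(2-phenylethyl)-6-{[(1E,3E)-4-(phenylsulfanyl)buta-1,3-dien-1-yl]oxy}-4H-chromen-4-one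
Conditions: 16, NaH, THF, 0 °C; then 15, −78 → 0 °C; chromatography on Et3N-deactivated silica
Reagents that add atoms: none
Why: Horner–Wadsworth–Emmons olefination with the sulfur-stabilised phosphonate anion should give the vinyl sulfide mainly with (E) geometry, the (1E,3E) isomer is separated, and any 3Z isomer is in any case a poor diene in the next step.

**Step 9**
Reactants: 5 2-(methanesulfinyl)-6-(2-phenylethyl)-4H-pyran-4-one; 17 (1E,3E)-1-(ArO)-4-(phenylsulfanyl)buta-1,3-diene
Product: 19 (5R,8S)-8-(ArO)-2-(2-phenylethyl)-5-(phenylsulfanyl)-5,8-dihydro-4H-chromen-4-one, via sulfinyl cycloadduct 18 (not isolated)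
Conditions: 5 (1.3 equiv, of the enantiomeric series that gives (5R,8S)-19), CH2Cl2, 12 kbar, 25 °C; then 40 °C at 1 bar if 18 persists
Reagents that add atoms: none
Why: Diene 17 and the C2=C3 bond of 5 (an enone whose β-carbon carries the sulfinyl group) should combine in a concerted, suprafacial [4+2] cycloaddition that closes the six-membered carbocycle by forming C4a–C5 and C8a–C8 together, and adduct 18 should then lose methanesulfenic acid by syn-elimination across C8a–C4a, which restores the pyranone. The closest known reaction type is the tandem Diels–Alder reaction/sulfoxide elimination of enantiopure sulfinylquinones and of β-sulfinyl enones used as ynone equivalents; a 4-pyranone activated only in this way is a new and less reactive member of that class, hence the high pressure. Regiochemistry: the diene terminus remote from sulfur (the aryloxy-bearing carbon, largest HOMO coefficient) should bond to C2 of 5, the β-carbon of the vinylogous ester, so that sulfur ends at C5 and the aryl ether at C8. The (E,E) geometry of 17 makes the C5–S and C8–O bonds cis, and their absolute configuration is set by the sulfur stereocentre of 5: in the rotamer with S–O syn-periplanar to C2=C3 the S-methyl group covers one face, and the diene should add to the other face with the pyranone ring endo, which for the appropriate sulfoxide enantiomer leads to (5R,8S). The step needs one regiochemistry, one face and elimination only toward C4a; the last is secured because the 4a-hydrogen is cis to sulfur and α to the ketone, whereas loss of the C8 hydrogen would give a non-conjugated enol ether.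

**Step 10**
Reactants: 19 (5R,8S)-8-(ArO)-2-(2-phenylethyl)-5-(phenylsulfanyl)-5,8-dihydro-4H-chromen-4-one
Product: 22 (7S,8S)-8-(ArO)-7-hydroxy-2-(2-phenylethyl)-7,8-dihydro-4H-chromen-4-one, via allylic sulfoxide 20 (not isolated), via allylic sulfenate 21 (not isolated)
Conditions: mCPBA (1.0 equiv), CH2Cl2, −78 °C; then P(OMe)3, MeOH, −78 → 0 °C
Reagents that add atoms: 3-chloroperoxybenzoic acid, OOC(=O)c1cccc(Cl)c1
Why: Mislow–Evans sequence, in which chemoselective S-oxidation gives sulfoxide 20, its suprafacial [2,3]-sigmatropic shift moves oxygen to C7 on the face that carried sulfur at C5 (so 7-O is cis to the 8-aryloxy group) while the alkene moves into conjugation with the pyranone, and the phosphite cleaves the S–O bond of sulfenate 21.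

**Step 11**
Reactants: 22 (7S,8S)-8-(ArO)-7-hydroxy-2-(2-phenylethyl)-7,8-dihydro-4H-chromen-4-one
Product: 23 (7S,8S)-8-(ArO)-2-(2-phenylethyl)-7-[(triethylsilyl)oxy]-7,8-dihydro-4H-chromen-4-one
Conditions: Et3SiCl, imidazole, CH2Cl2, 0 °C
Reagents that add atoms: chlorotriethylsilane, CC[Si](Cl)(CC)CC
Why: Silylation of the secondary alcohol, which removes its hydroxyl-directing effect and adds bulk on the lower face for the epoxidation.

**Step 12**
Reactants: 23 (7S,8S)-8-(ArO)-2-(2-phenylethyl)-7-[(triethylsilyl)oxy]-7,8-dihydro-4H-chromen-4-one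
Product: 26 (5S,6R,7S,8S)-8-(ArO)-5,6,7-trihydroxy-2-(2-phenylethyl)-5,6,7,8-tetrahydro-4H-chromen-4-one, via epoxide 24 (not isolated), via 7-O-silyl diol 25 (not isolated)
Conditions: dimethyldioxirane (1.2 equiv), acetone, −20 °C; then THF–H2O–AcOH, 0 → 23 °C
Reagents that add atoms: dimethyldioxirane, CC1(C)OO1; water, O
Why: Dimethyldioxirane should epoxidise the electron-rich C5=C6 bond on the face anti to the 7-silyloxy and 8-aryloxy groups, acid-catalysed attack of water at C5 (the carbon stabilised by the pyranone ring oxygen) with inversion should give the 5,6-trans diol with 6-OH trans to 7-O, and the same medium cleaves the triethylsilyl ether.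

**Compound list**

1 | 4,4-bis(methylsulfanyl)but-3-en-2-one | CC(=O)C=C(SC)SC | starting material
2 | 3-phenylpropanoyl chloride | O=C(Cl)CCc1ccccc1 | starting material
3 | 1,1-bis(methylsulfanyl)-7-phenylhept-1-ene-3,5-dione | CSC(SC)=CC(=O)CC(=O)CCc1ccccc1 | intermediate
4 | 2-(methylsulfanyl)-6-(2-phenylethyl)-4H-pyran-4-one | CSc1cc(=O)cc(CCc2ccccc2)o1 | intermediate
5 | 2-(methanesulfinyl)-6-(2-phenylethyl)-4H-pyran-4-one (one enantiomer; sulfur stereocentre left unspecified in the SMILES of 5, 18 and F10) | CS(=O)c1cc(=O)cc(CCc2ccccc2)o1 | intermediate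
6 | 1-(2-hydroxy-4-methoxyphenyl)ethan-1-one (paeonol) | CC(=O)c1ccc(OC)cc1O | starting material
7 | potassium 5-acetyl-4-hydroxy-2-methoxyphenyl sulfate | CC(=O)c1cc(OS(=O)(=O)[O-])c(OC)cc1O.[K+] | intermediate
8 | 1-(2,5-dihydroxy-4-methoxyphenyl)ethan-1-one | CC(=O)c1cc(O)c(OC)cc1O | intermediate
9 | 1-[5-(benzyloxy)-2-hydroxy-4-methoxyphenyl]ethan-1-one | CC(=O)c1cc(OCc2ccccc2)c(OC)cc1O | intermediate
10 | ethyl 3-phenylpropanoate | CCOC(=O)CCc1ccccc1 | starting material
11 | 1-[5-(benzyloxy)-2-hydroxy-4-methoxyphenyl]-5-phenylpentane-1,3-dione | O=C(CC(=O)CCc1ccccc1)c1cc(OCc2ccccc2)c(OC)cc1O | intermediate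
12 | 6-(benzyloxy)-7-methoxy-2-(2-phenylethyl)-4H-chromen-4-one | COc1cc2oc(CCc3ccccc3)cc(=O)c2cc1OCc1ccccc1 | intermediate
13 | 6-hydroxy-7-methoxy-2-(2-phenylethyl)-4H-chromen-4-one | COc1cc2oc(CCc3ccccc3)cc(=O)c2cc1O | intermediate
14 | propynal | C#CC=O | starting material
15 | (2E)-3-(ArO)prop-2-enal | COc1cc2oc(CCc3ccccc3)cc(=O)c2cc1O/C=C/C=O | intermediate
16 | diethyl [(phenylsulfanyl)methyl]phosphonate | CCOP(=O)(CSc1ccccc1)OCC | starting material
17 | 7-methoxy-2-(2-phenylethyl)-6-{[(1E,3E)-4-(phenylsulfanyl)buta-1,3-dien-1-yl]oxy}-4H-chromen-4-one | COc1cc2oc(CCc3ccccc3)cc(=O)c2cc1O/C=C/C=C/Sc1ccccc1 | intermediate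
18 | (4aR,5R,8S,8aS)-8-(ArO)-8a-(methanesulfinyl)-2-(2-phenylethyl)-5-(phenylsulfanyl)-4a,5,8,8a-tetrahydro-4H-chromen-4-one (cis-fused endo cycloadduct) | CS(=O)[C@@]12OC(CCc3ccccc3)=CC(=O)[C@@H]1[C@H](Sc1ccccc1)C=C[C@@H]2Oc1cc2c(=O)cc(CCc3ccccc3)oc2cc1OC | intermediate
19 | (5R,8S)-8-(ArO)-2-(2-phenylethyl)-5-(phenylsulfanyl)-5,8-dihydro-4H-chromen-4-one | O=c1cc(CCc2ccccc2)oc2c1[C@H](Sc1ccccc1)C=C[C@@H]2Oc1cc2c(=O)cc(CCc3ccccc3)oc2cc1OC | intermediate
20 | (5R,8S)-8-(ArO)-5-(benzenesulfinyl)-2-(2-phenylethyl)-5,8-dihydro-4H-chromen-4-one (both configurations at sulfur) | O=c1cc(CCc2ccccc2)oc2c1[C@H](S(=O)c1ccccc1)C=C[C@@H]2Oc1cc2c(=O)cc(CCc3ccccc3)oc2cc1OC | intermediate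
21 | (7S,8S)-8-(ArO)-2-(2-phenylethyl)-7-[(phenylsulfanyl)oxy]-7,8-dihydro-4H-chromen-4-one | O=c1cc(CCc2ccccc2)oc2c1C=C[C@H](OSc1ccccc1)[C@@H]2Oc1cc2c(=O)cc(CCc3ccccc3)oc2cc1OC | intermediate
22 | (7S,8S)-8-(ArO)-7-hydroxy-2-(2-phenylethyl)-7,8-dihydro-4H-chromen-4-one | O=c1cc(CCc2ccccc2)oc2c1C=C[C@H](O)[C@@H]2Oc1cc2c(=O)cc(CCc3ccccc3)oc2cc1OC | intermediate
23 | (7S,8S)-8-(ArO)-2-(2-phenylethyl)-7-[(triethylsilyl)oxy]-7,8-dihydro-4H-chromen-4-one | O=c1cc(CCc2ccccc2)oc2c1C=C[C@H](O[Si](CC)(CC)CC)[C@@H]2Oc1cc2c(=O)cc(CCc3ccccc3)oc2cc1OC | intermediate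
24 | (5R,6R,7S,8S)-5,6-epoxide of 23 (oxirane anti to the silyloxy and aryloxy groups) | O=c1cc(CCc2ccccc2)oc2c1[C@H]1O[C@H]1[C@H](O[Si](CC)(CC)CC)[C@@H]2Oc1cc2c(=O)cc(CCc3ccccc3)oc2cc1OC | intermediate
25 | (5S,6R,7S,8S)-8-(ArO)-5,6-dihydroxy-2-(2-phenylethyl)-7-[(triethylsilyl)oxy]-5,6,7,8-tetrahydro-4H-chromen-4-one | O=c1cc(CCc2ccccc2)oc2c1[C@H](O)[C@@H](O)[C@H](O[Si](CC)(CC)CC)[C@@H]2Oc1cc2c(=O)cc(CCc3ccccc3)oc2cc1OC | intermediate
26 | (5S,6R,7S,8S)-5,6,7-trihydroxy-8-{[7-methoxy-4-oxo-2-(2-phenylethyl)-4H-chromen-6-yl]oxy}-2-(2-phenylethyl)-5,6,7,8-tetrahydro-4H-chromen-4-one | COc1cc2oc(CCc3ccccc3)cc(=O)c2cc1O[C@@H]1c2oc(CCc3ccccc3)cc(=O)c2[C@H](O)[C@@H](O)[C@@H]1O | target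

**Count**

Total steps: 12. Longest linear sequence: 10 steps (6 to 26, steps 3 to 12); the dienophile branch (steps 1 and 2) joins at step 9.

**Steps most likely to fail**

Step 9. The vinylogous ester 5 may be too weak a dienophile, so that forcing conditions erode the facial selectivity, isomerise the diene or let the product aromatise by loss of thiophenol or of the phenol. One calibration run settles the sense of induction, and with it which tartrate is used in step 2. The fallback separates activation from stereocontrol. It sets out from 4 and 17: excess mCPBA converts 4 into the sulfone 2-(methanesulfonyl)-6-(2-phenylethyl)-4H-pyran-4-one F1, a β-sulfonyl enone of the kind used as an ynone equivalent. F1 and 17 in toluene at 40–60 °C should give the racemic sulfonyl cycloadduct F2, from which Et3N expels methanesulfinate to give 19 together with its enantiomer F3. The racemate is taken through the conditions of step 10, by way of 20 and 21 and their enantiomers F4 and F5, to 22 and its enantiomer F6. Lipase-catalysed acylation (immobilised Candida antarctica lipase B, vinyl acetate, tert-butyl methyl ether, 30 °C) is expected from the usual model for secondary alcohols to acylate the (7R) alcohol to acetate F7 and to leave 22, where the route is rejoined.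

Step 10. Ionisation of the doubly allylic C5–S(O)Ph bond (the cation is stabilised by the pyranone oxygen), followed by loss of a proton from C8 and aromatisation, may outrun the [2,3] shift and the slow cleavage of the sulfenate. The fallback carries selenium instead of sulfur, because an allylic selenoxide rearranges far below 0 °C and the selenenate is hydrolysed without a thiophile. It sets out from 15: diethyl [(phenylselanyl)methyl]phosphonate F8 (from diethyl (iodomethyl)phosphonate and NaSePh) is deprotonated with NaH and condensed with 15 to give the (1E,3E)-selanyl diene F9. Cycloaddition of F9 with 5 (enantiomer chosen for the (5R,8S) product) under the conditions of step 9 should give, through the sulfinyl cycloadduct F10, the allylic selenide F11. H2O2 and pyridine in CH2Cl2 at −78 °C give selenoxide F12, which rearranges to selenenate F13; aqueous work-up hydrolyses it to 22, where the route is rejoined.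

Step 12. Opening of the epoxide through a free C5 cation may give the cis-diol by front-side capture of water, and the acid may also trigger elimination toward the aromatic chromone. The fallback builds the trans-diol by syn-dihydroxylation and inversion at C5. It sets out from 23: OsO4 (catalytic) with N-methylmorpholine N-oxide should add anti to the silyloxy group to give the (5R,6R)-cis-diol F14. SO2Cl2 and Et3N convert it into cyclic sulfate F15. Bu4N(O2CPh) opens F15 at C5, the pyranone-activated carbon, with inversion to give the 5-benzoate 6-hydrogen sulfate F16. Dilute H2SO4 in wet THF removes the sulfate and silyl groups to give 5-benzoate F17, and K2CO3 in methanol gives 26.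

**Further compounds**

F1 | step 9 | 2-(methanesulfonyl)-6-(2-phenylethyl)-4H-pyran-4-one | CS(=O)(=O)c1cc(=O)cc(CCc2ccccc2)o1
F2 | step 9 | racemic 8a-methanesulfonyl cycloadduct, relative configuration as in 18 (one enantiomer drawn) | CS(=O)(=O)[C@@]12OC(CCc3ccccc3)=CC(=O)[C@@H]1[C@H](Sc1ccccc1)C=C[C@@H]2Oc1cc2c(=O)cc(CCc3ccccc3)oc2cc1OC
F3 | step 9 | (5S,8R)-enantiomer of 19 | O=c1cc(CCc2ccccc2)oc2c1[C@@H](Sc1ccccc1)C=C[C@H]2Oc1cc2c(=O)cc(CCc3ccccc3)oc2cc1OC
F4 | step 9 | (5S,8R)-enantiomer of 20 | O=c1cc(CCc2ccccc2)oc2c1[C@@H](S(=O)c1ccccc1)C=C[C@H]2Oc1cc2c(=O)cc(CCc3ccccc3)oc2cc1OC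
F5 | step 9 | (7R,8R)-enantiomer of 21 | O=c1cc(CCc2ccccc2)oc2c1C=C[C@@H](OSc1ccccc1)[C@H]2Oc1cc2c(=O)cc(CCc3ccccc3)oc2cc1OC
F6 | step 9 | (7R,8R)-enantiomer of 22 | O=c1cc(CCc2ccccc2)oc2c1C=C[C@@H](O)[C@H]2Oc1cc2c(=O)cc(CCc3ccccc3)oc2cc1OC
F7 | step 9 | (7R,8R)-7-acetoxy-8-(ArO)-2-(2-phenylethyl)-7,8-dihydro-4H-chromen-4-one | O=c1cc(CCc2ccccc2)oc2c1C=C[C@@H](OC(C)=O)[C@H]2Oc1cc2c(=O)cc(CCc3ccccc3)oc2cc1OC
F8 | step 10 | diethyl [(phenylselanyl)methyl]phosphonate | CCOP(=O)(C[Se]c1ccccc1)OCC
F9 | step 10 | 7-methoxy-2-(2-phenylethyl)-6-{[(1E,3E)-4-(phenylselanyl)buta-1,3-dien-1-yl]oxy}-4H-chromen-4-one | COc1cc2oc(CCc3ccccc3)cc(=O)c2cc1O/C=C/C=C/[Se]c1ccccc1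
F10 | step 10 | (4aS,5R,8S,8aS)-8-(ArO)-8a-(methanesulfinyl)-2-(2-phenylethyl)-5-(phenylselanyl)-4a,5,8,8a-tetrahydro-4H-chromen-4-one | CS(=O)[C@@]12OC(CCc3ccccc3)=CC(=O)[C@@H]1[C@H]([Se]c1ccccc1)C=C[C@@H]2Oc1cc2c(=O)cc(CCc3ccccc3)oc2cc1OC
F11 | step 10 | (5R,8S)-8-(ArO)-2-(2-phenylethyl)-5-(phenylselanyl)-5,8-dihydro-4H-chromen-4-one | O=c1cc(CCc2ccccc2)oc2c1[C@H]([Se]c1ccccc1)C=C[C@@H]2Oc1cc2c(=O)cc(CCc3ccccc3)oc2cc1OC
F12 | step 10 | (5R,8S)-8-(ArO)-5-(benzeneseleninyl)-2-(2-phenylethyl)-5,8-dihydro-4H-chromen-4-one | O=c1cc(CCc2ccccc2)oc2c1[C@H]([Se](=O)c1ccccc1)C=C[C@@H]2Oc1cc2c(=O)cc(CCc3ccccc3)oc2cc1OC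
F13 | step 10 | (7S,8S)-8-(ArO)-2-(2-phenylethyl)-7-[(phenylselanyl)oxy]-7,8-dihydro-4H-chromen-4-one | O=c1cc(CCc2ccccc2)oc2c1C=C[C@H](O[Se]c1ccccc1)[C@@H]2Oc1cc2c(=O)cc(CCc3ccccc3)oc2cc1OC
F14 | step 12 | (5R,6R,7S,8S)-8-(ArO)-5,6-dihydroxy-2-(2-phenylethyl)-7-[(triethylsilyl)oxy]-5,6,7,8-tetrahydro-4H-chromen-4-one | O=c1cc(CCc2ccccc2)oc2c1[C@@H](O)[C@@H](O)[C@H](O[Si](CC)(CC)CC)[C@@H]2Oc1cc2c(=O)cc(CCc3ccccc3)oc2cc1OC
F15 | step 12 | 5,6-cyclic sulfate of F14 | O=c1cc(CCc2ccccc2)oc2c1[C@H]1OS(=O)(=O)O[C@H]1[C@H](O[Si](CC)(CC)CC)[C@@H]2Oc1cc2c(=O)cc(CCc3ccccc3)oc2cc1OC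
F16 | step 12 | (5S,6R,7R,8S)-8-(ArO)-5-(benzoyloxy)-2-(2-phenylethyl)-7-[(triethylsilyl)oxy]-5,6,7,8-tetrahydro-4H-chromen-4-on-6-yl hydrogen sulfate | O=c1cc(CCc2ccccc2)oc2c1[C@H](OC(=O)c1ccccc1)[C@@H](OS(=O)(=O)O)[C@H](O[Si](CC)(CC)CC)[C@@H]2Oc1cc2c(=O)cc(CCc3ccccc3)oc2cc1OC
F17 | step 12 | 5-O-benzoate of 26 | O=c1cc(CCc2ccccc2)oc2c1[C@H](OC(=O)c1ccccc1)[C@@H](O)[C@H](O)[C@@H]2Oc1cc2c(=O)cc(CCc3ccccc3)oc2cc1OC
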